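**Retrosynthetic overview**
- The last bond made is the palmitate ester C–O bond, by Mitsunobu esterification of the benzylic alcohol of 19, which comes from 18 by acid removal of the MOM and TBS groups.
- Ring B is the benzoate ring in which C1' (bearing CO2Me) lies between C2' (bearing the ether oxygen to ring A) and C6' (bearing OH), with the methyl on C4'. It is cut at C2'–C3' and C1'–C6': C1'/C2' are the alkyne carbons of aryloxypropiolate 12, and C3'–C6' are the four-carbon chain of the senecioate-derived vinylketene acetal 15. A [4+2] addition and loss of methanol build the ring.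
- The crowded diaryl ether oxygen is the phenol oxygen of ring A. It is joined to the two-carbon unit beforehand by O-dichlorovinylation of phenol 6 with trichloroethylene, then n-BuLi and methyl chloroformate.
- Ring A is bought as 5-methoxysalicylaldehyde and only decorated (C3 bromination, hydroxylation, MOM, reduction, TBS). Ring B is the only ring formed, in step 9.

Key step: step 9

Assumption: the target has no stereocentre, and the tri-ortho-substituted diaryl ether axis is not configurationally stable, so "single enantiomer" is taken to mean the one achiral constitution; no stereocontrol is required.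

**Route**

Step 1
Reactants: 1 2-hydroxy-5-methoxybenzaldehyde
Product: 2 3-bromo-2-hydroxy-5-methoxybenzaldehyde
Conditions: Br2 (1.05 equiv), NaOAc, AcOH, rt
Reagents that add atoms: bromine, BrBr
Why: Electrophilic aromatic bromination directed by the free phenol, whose para position is blocked by the methoxy group, should place bromine at C3 ortho to the hydroxyl.

Step 2
Reactants: 2 3-bromo-2-hydroxy-5-methoxybenzaldehyde
Product: 3 2,3-dihydroxy-5-methoxybenzaldehyde
Conditions: Cu powder (cat.), 8% aq NaOH, reflux, N2; then aq HCl
Reagents that add atoms: sodium hydroxide, [Na+].[OH-]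
Why: Copper-mediated Ullmann-type hydroxylation of an ortho-bromophenoxide in hot aqueous alkali, the reaction type that turns 5-bromovanillin into 5-hydroxyvanillin, should replace bromide by hydroxide while the phenoxide shields the aldehyde from Cannizzaro disproportionation.

Step 3
Reactants: 3 2,3-dihydroxy-5-methoxybenzaldehyde
Product: 4 2-hydroxy-5-methoxy-3-(methoxymethoxy)benzaldehyde
Conditions: NaH (2.1 equiv), DMF, 0 °C to rt; MOMCl (1.0 equiv), 0 °C
Reagents that add atoms: chloromethyl methyl ether, COCCl
Why: Williamson alkylation of the dianion, in which the C2 phenoxide is stabilised by conjugation with the formyl group and chelated to sodium, so that one equivalent of MOMCl should react at the more basic and less hindered C3 phenoxide.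

Step 4
Reactants: 4 2-hydroxy-5-methoxy-3-(methoxymethoxy)benzaldehyde
Product: 5 2-(hydroxymethyl)-4-methoxy-6-(methoxymethoxy)phenol
Conditions: NaBH4, MeOH/THF, 0 °C
Reagents that add atoms: none
Why: Borohydride reduction of the aldehyde to the primary alcohol leaves the MOM acetal and the aryl ethers untouched.

Step 5
Reactants: 5 2-(hydroxymethyl)-4-methoxy-6-(methoxymethoxy)phenol
Product: 6 2-{[(tert-butyldimethylsilyl)oxy]methyl}-4-methoxy-6-(methoxymethoxy)phenol
Conditions: TBSCl (1.05 equiv), imidazole, CH2Cl2, 0 °C
Reagents that add atoms: tert-butyldimethylsilyl chloride, CC(C)(C)[Si](C)(C)Cl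
Why: Silylation of the primary benzylic alcohol should outpace that of the phenol, which is flanked by two ortho substituents and hydrogen-bonded to the MOM oxygen, so one equivalent of TBSCl should give the mono-silyl ether.

Step 6
Reactants: 6 2-{[(tert-butyldimethylsilyl)oxy]methyl}-4-methoxy-6-(methoxymethoxy)phenol; 7 trichloroethylene
Product: 9 tert-butyl[(2-{[(E)-1,2-dichloroethenyl]oxy}-5-methoxy-3-(methoxymethoxy)phenyl)methoxy]dimethylsilane, via dichloroacetylene 8 (not isolated)
Conditions: K2CO3, DMF, 70 °C
Reagents that add atoms: none
Why: Base eliminates HCl from trichloroethylene to dichloroacetylene, and anti addition of the phenoxide across this small linear electrophile gives the (E)-1,2-dichlorovinyl ether, a known O-vinylation that tolerates 2,6-disubstituted phenols.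

Step 7
Reactants: 9 tert-butyl[(2-{[(E)-1,2-dichloroethenyl]oxy}-5-methoxy-3-(methoxymethoxy)phenyl)methoxy]dimethylsilane
Product: 12 methyl 3-{2-[(tert-butyldimethylsilyloxy)methyl]-4-methoxy-6-(methoxymethoxy)phenoxy}prop-2-ynoate, via chloroalkynyl ether 10 (not isolated), via lithium aryloxyacetylide 11 (not isolated)
Conditions: n-BuLi (2.2 equiv), THF, –78 to –40 °C; ClCO2Me, –78 to 0 °C
Reagents that add atoms: methyl chloroformate, COC(=O)Cl
Why: Deprotonation of the dichlorovinyl ether and loss of LiCl give the chloroalkynyl ether, chlorine–lithium exchange with the second equivalent of n-BuLi gives the lithium aryloxyacetylide, and C-acylation with the chloroformate gives the ynoate (the known ynol ether synthesis from dichlorovinyl ethers followed by acetylide acylation), all faster at low temperature than ortho-lithiation next to the MOM group.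

Step 8
Reactants: 13 methyl 3-methylbut-2-enoate
Product: 15 1-methoxy-3-methyl-1-(trimethylsilyloxy)buta-1,3-diene (E/Z mixture), via lithium dienolate 14 (not isolated)
Conditions: LDA, THF, –78 °C; TMSCl, –78 °C to rt; distil
Reagents that add atoms: chlorotrimethylsilane, C[Si](C)(C)Cl
Why: γ-Deprotonation of the senecioate by LDA gives the extended dienolate, which is silylated on oxygen to the vinylketene silyl acetal, the known preparation of this diene.

Step 9
Reactants: 12 methyl 3-{2-[(tert-butyldimethylsilyloxy)methyl]-4-methoxy-6-(methoxymethoxy)phenoxy}prop-2-ynoate; 15 1-methoxy-3-methyl-1-(trimethylsilyloxy)buta-1,3-diene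
Product: 18 methyl 2-{2-[(tert-butyldimethylsilyloxy)methyl]-4-methoxy-6-(methoxymethoxy)phenoxy}-6-hydroxy-4-methylbenzoate, via cyclohexadiene cycloadduct 16 (not isolated), via aryl trimethylsilyl ether 17 (not isolated)
Conditions: 15 (3 equiv), PhMe, 100 °C, sealed tube; then 0.1 M aq HCl/THF, 0 °C, brief
Reagents that add atoms: none
Why: Proposed new method: the ester makes Cβ of the ynoate (the carbon bearing the aryloxy group) the electrophilic terminus, and the CH2 terminus of the vinylketene acetal, which carries the largest HOMO coefficient, should bond to it while the ketene-acetal carbon bonds to the ester-bearing Cα, either in one asynchronous [4+2] transition state or by a vinylogous Mukaiyama–Michael addition followed by 6-exo-trig attack of Cα on the silyloxycarbenium carbon. The closest known reaction type is the Diels–Alder/aromatisation of 1-alkoxy-1-silyloxybuta-1,3-dienes with propiolates and acetylenedicarboxylates to give salicylates; a 3-aryloxypropiolate has not been used as the two-carbon partner, but an aryloxy group is a weaker donor than alkoxy or amino, so the ynoate should keep enough acceptor character. Ring B closes as a six-membered carbocycle by this intermolecular [4+2] (or Michael–Claisen) mode, and the cyclohexa-1,4-diene 16 aromatises by 1,4-loss of methanol from its mixed methyl silyl ketal to the aryl silyl ether 17, which dilute acid cleaves to the hydrogen-bonded phenol. The only stereocentre formed is the ketal carbon of 16, which is racemic and is erased on aromatisation, as is the E/Z geometry of the diene. The selectivity needed is regiochemical (ester between hydroxyl and aryloxy, methyl para to the ester); it is secured by the matched polarity of the two partners and reinforced sterically, since the bulky ketene-acetal terminus avoids the hindered aryloxy carbon. The MOM and TBS ethers are inert to the neutral thermal conditions and should survive the brief cold acid work-up.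

Step 10
Reactants: 18 methyl 2-{2-[(tert-butyldimethylsilyloxy)methyl]-4-methoxy-6-(methoxymethoxy)phenoxy}-6-hydroxy-4-methylbenzoate
Product: 19 methyl 2-hydroxy-6-[2-hydroxy-6-(hydroxymethyl)-4-methoxyphenoxy]-4-methylbenzoate
Conditions: 3 M aq HCl/THF (1:4), 40 °C
Reagents that add atoms: none
Why: Acid-catalysed hydrolysis of the MOM acetal and of the primary TBS ether in aqueous THF, with methanol avoided so that the benzylic alcohol cannot be etherified and with the hydrogen-bonded methyl salicylate stable to dilute acid.

Step 11
Reactants: 19 methyl 2-hydroxy-6-[2-hydroxy-6-(hydroxymethyl)-4-methoxyphenoxy]-4-methylbenzoate; 20 palmitic acid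
Product: 21 betaethrin E, methyl 2-{2-[(hexadecanoyloxy)methyl]-6-hydroxy-4-methoxyphenoxy}-6-hydroxy-4-methylbenzoate
Conditions: PPh3, DIAD, THF, 0 °C to rt
Reagents that add atoms: none
Why: Mitsunobu esterification, in which the phosphonium activates only the aliphatic benzylic hydroxyl and the carboxylic acid, about five pKa units more acidic than either phenol, is the pronucleophile that displaces it, so the phenols need no protection (known chemoselective esterification of phenolic alcohols).

**Compound list**

1 | 2-hydroxy-5-methoxybenzaldehyde | COc1ccc(O)c(C=O)c1 | starting material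
2 | 3-bromo-2-hydroxy-5-methoxybenzaldehyde | COc1cc(Br)c(O)c(C=O)c1 | intermediate
3 | 2,3-dihydroxy-5-methoxybenzaldehyde | COc1cc(O)c(O)c(C=O)c1 | intermediate
4 | 2-hydroxy-5-methoxy-3-(methoxymethoxy)benzaldehyde | COCOc1cc(OC)cc(C=O)c1O | intermediate
5 | 2-(hydroxymethyl)-4-methoxy-6-(methoxymethoxy)phenol | COCOc1cc(OC)cc(CO)c1O | intermediate
6 | 2-{[(tert-butyldimethylsilyl)oxy]methyl}-4-methoxy-6-(methoxymethoxy)phenol | COCOc1cc(OC)cc(CO[Si](C)(C)C(C)(C)C)c1O | intermediate
7 | trichloroethylene | ClC=C(Cl)Cl | starting material
8 | dichloroacetylene (formed in situ) | ClC#CCl | intermediate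
9 | tert-butyl[(2-{[(E)-1,2-dichloroethenyl]oxy}-5-methoxy-3-(methoxymethoxy)phenyl)methoxy]dimethylsilane | Cl/C=C(/Cl)Oc1c(CO[Si](C)(C)C(C)(C)C)cc(OC)cc1OCOC | intermediate
10 | tert-butyl({2-[(chloroethynyl)oxy]-5-methoxy-3-(methoxymethoxy)phenyl}methoxy)dimethylsilane (chloroalkynyl ether, in situ) | ClC#COc1c(CO[Si](C)(C)C(C)(C)C)cc(OC)cc1OCOC | intermediate
11 | lithium aryloxyacetylide of 10 (in situ) | [Li]C#COc1c(CO[Si](C)(C)C(C)(C)C)cc(OC)cc1OCOC | intermediate
12 | methyl 3-{2-[(tert-butyldimethylsilyloxy)methyl]-4-methoxy-6-(methoxymethoxy)phenoxy}prop-2-ynoate | COC(=O)C#COc1c(CO[Si](C)(C)C(C)(C)C)cc(OC)cc1OCOC | intermediate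
13 | methyl 3-methylbut-2-enoate | COC(=O)C=C(C)C | starting material
14 | lithium 1-methoxy-3-methylbuta-1,3-dien-1-olate (in situ) | C=C(C)C=C(OC)O[Li] | intermediate
15 | 1-methoxy-3-methyl-1-(trimethylsilyloxy)buta-1,3-diene (E/Z mixture) | C=C(C)C=C(OC)O[Si](C)(C)C | intermediate
16 | methyl 2-{2-[(tert-butyldimethylsilyloxy)methyl]-4-methoxy-6-(methoxymethoxy)phenoxy}-6-methoxy-4-methyl-6-(trimethylsilyloxy)cyclohexa-1,4-diene-1-carboxylate (racemic, in situ) | COC(=O)C1=C(Oc2c(CO[Si](C)(C)C(C)(C)C)cc(OC)cc2OCOC)CC(C)=CC1(OC)O[Si](C)(C)C | intermediate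
17 | methyl 2-{2-[(tert-butyldimethylsilyloxy)methyl]-4-methoxy-6-(methoxymethoxy)phenoxy}-4-methyl-6-(trimethylsilyloxy)benzoate (in situ) | COC(=O)c1c(O[Si](C)(C)C)cc(C)cc1Oc1c(CO[Si](C)(C)C(C)(C)C)cc(OC)cc1OCOC | intermediate
18 | methyl 2-{2-[(tert-butyldimethylsilyloxy)methyl]-4-methoxy-6-(methoxymethoxy)phenoxy}-6-hydroxy-4-methylbenzoate | COC(=O)c1c(O)cc(C)cc1Oc1c(CO[Si](C)(C)C(C)(C)C)cc(OC)cc1OCOC | intermediate
19 | methyl 2-hydroxy-6-[2-hydroxy-6-(hydroxymethyl)-4-methoxyphenoxy]-4-methylbenzoate | COC(=O)c1c(O)cc(C)cc1Oc1c(CO)cc(OC)cc1O | intermediate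
20 | palmitic acid (hexadecanoic acid) | CCCCCCCCCCCCCCCC(=O)O | starting material
21 | betaethrin E | CCCCCCCCCCCCCCCC(=O)OCc1cc(OC)cc(O)c1Oc1cc(C)cc(O)c1C(=O)OC | target

**Step count**
Total: 11 steps. Longest linear sequence: 10 steps (steps 1–7, 9, 10, 11); step 8 is a one-step side branch.

**Steps most likely to fail**

1. Step 9 (proposed new method). Donation from the aryloxy oxygen may slow the cycloaddition so much that the diene is lost first to silyl transfer or hydrolysis. Alternatively the reaction may run stepwise and the intermediate may expel aryloxide (addition–elimination at the alkyne) instead of closing the ring. The fallback uses known chemistry: ring B is taken from an existing arene and the diaryl ether is made by metal-catalysed C–O coupling. It sets out from phenol 6 and returns at 19. Commercial methyl 2,6-dihydroxy-4-methylbenzoate (COC(=O)c1c(O)cc(C)cc1O) is symmetric, so its mono-protection raises no regiochemical question. MOMCl/i-Pr2NEt converts it into methyl 2-hydroxy-6-(methoxymethoxy)-4-methylbenzoate F1, and Tf2O/pyridine then gives methyl 2-(methoxymethoxy)-4-methyl-6-{[(trifluoromethyl)sulfonyl]oxy}benzoate F2. Pd-catalysed etherification of 6 with F2 (Pd(OAc)2, a bulky di-tert-butylbiarylphosphine such as t-BuXPhos, K3PO4, toluene, 100 °C) should give methyl 2-{2-[(tert-butyldimethylsilyloxy)methyl]-4-methoxy-6-(methoxymethoxy)phenoxy}-6-(methoxymethoxy)-4-methylbenzoate F3. The aqueous HCl/THF treatment of step 10 then removes both MOM groups and the TBS group to give 19.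

2. Step 3. Regiocontrol in the mono-alkylation of the catechol dianion may be incomplete, with alkylation at the chelated C2 phenoxide or double alkylation. The fallback replaces selective protection by exhaustive protection and chelation-directed deprotection. It sets out from 3 and returns at 4. Excess MOMCl/i-Pr2NEt (CH2Cl2) protects both hydroxyls to give 5-methoxy-2,3-bis(methoxymethoxy)benzaldehyde F4. MgBr2·OEt2 (Et2O/CH2Cl2, 0 °C to rt) should then cleave only the MOM group ortho to the formyl group, because magnesium chelated between the formyl oxygen and the neighbouring acetal oxygen activates that acetal alone.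

3. Step 11. A phenol may compete as the nucleophile (benzyl aryl ether formation), or the activated benzylic alcohol may ionise, eroding chemoselectivity. The fallback installs the ester while the ring-A phenol is still masked. It sets out from 18 and returns at 21, replacing steps 10 and 11. HF·pyridine (THF/pyridine, 0 °C) should remove only the primary TBS ether to give methyl 2-hydroxy-6-[2-(hydroxymethyl)-4-methoxy-6-(methoxymethoxy)phenoxy]-4-methylbenzoate F5. Palmitoyl chloride/pyridine (CH2Cl2, –20 °C) should acylate the primary alcohol in preference to the hydrogen-bonded, deactivated salicylate hydroxyl to give methyl 2-{2-[(hexadecanoyloxy)methyl]-4-methoxy-6-(methoxymethoxy)phenoxy}-6-hydroxy-4-methylbenzoate F6. Dilute aqueous HCl in THF (rt to 40 °C) then removes the phenolic MOM group to give 21.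

**Further compounds**
F1 | step 9 | methyl 2-hydroxy-6-(methoxymethoxy)-4-methylbenzoate | COCOc1cc(C)cc(O)c1C(=O)OC
F2 | step 9 | methyl 2-(methoxymethoxy)-4-methyl-6-{[(trifluoromethyl)sulfonyl]oxy}benzoate | COCOc1cc(C)cc(OS(=O)(=O)C(F)(F)F)c1C(=O)OC
F3 | step 9 | methyl 2-{2-[(tert-butyldimethylsilyloxy)methyl]-4-methoxy-6-(methoxymethoxy)phenoxy}-6-(methoxymethoxy)-4-methylbenzoate | COCOc1cc(C)cc(Oc2c(CO[Si](C)(C)C(C)(C)C)cc(OC)cc2OCOC)c1C(=O)OC
F4 | step 3 | 5-methoxy-2,3-bis(methoxymethoxy)benzaldehyde | COCOc1cc(OC)cc(C=O)c1OCOC
F5 | step 11 | methyl 2-hydroxy-6-[2-(hydroxymethyl)-4-methoxy-6-(methoxymethoxy)phenoxy]-4-methylbenzoate | COC(=O)c1c(O)cc(C)cc1Oc1c(CO)cc(OC)cc1OCOC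
F6 | step 11 | methyl 2-{2-[(hexadecanoyloxy)methyl]-4-methoxy-6-(methoxymethoxy)phenoxy}-6-hydroxy-4-methylbenzoate | CCCCCCCCCCCCCCCC(=O)OCc1cc(OC)cc(OCOC)c1Oc1cc(C)cc(O)c1C(=O)OC
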